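| flask | substrate | solid reagent | temperature | remark | time |
|---|---|---|---|---|---|
| north | 0.50 M | 1.2 equiv | 45 °C | run made earlier |  |
| south-west | 0.50 M | 1.9 equiv | 67 °C | run made earlier |  |
| zeta | 0.50 M | 2.50 equiv | 75 °C |  | 20 h |
| gamma | 0.50 M | 2.50 equiv | 55 °C |  | 20 h |
| theta | 0.50 M | 2.50 equiv | 35 °C |  | 20 h |

- north (time / h: double product / %): 8.00: 0; 20.0: 9; 40.0: 23; 120: 31
- south-west (time / h: double product / %): 6.00: 1; 12.0: 13; 20.0: 19; 25.0: 19

(readings scatter by 2 percentage points)

- solid reagent is a solid; its amount is given per volume of the solution
- what was read earlier has a scatter of 2 percentage points, one standard deviation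
- at the start none of the solid reagent is in solution

- the flask with the highest amount of double product, in percent of the substrate charged ("all alike" if they lie within 1.5 percentage points) (zeta / gamma / theta / all alike)
- final double product, as a percentage of the substrate charged, in zeta
- final double product, as a percentage of the substrate charged, in gamma
- final double product, as a percentage of the substrate charged, in theta

A ratio of two times carries this reckoning. On a straight line between its readings at 20.0 h and 40.0 h, the north run reaches 13 % double product at 25.7 h, and the south-west run shows that reading at 12.0 h. Their quotient, 2.14, is the time stretch f between the two temperatures. It is a reading with the scatter of its runs, and it is assumed to belong to temperature, though south-west also has 1.9 equiv of solid reagent against 1.2 equiv. Spread evenly over the degrees, and with the amount of solid reagent set aside, it turns each flask's time into an estimated equivalent time at the north temperature: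

S = f^((T − T north)/(T south-west − T north)); equivalent time = S·t

Take the main step alone, at the constant rate r read from the same two north readings, 0.00700 h⁻¹ as a share of the charge. Adding up a constant rate gives a straight line, r·S·t. Gamma, with S = 1.41, has an equivalent time of 28.3 h, so this gives 19.8 %.

The next addition is the lag (induction period). North's line meets zero at 7.14 h, so:

double product = r·(S·t − t lag)

Gamma falls to 14.8 %. Theta, with S = 0.707, gives 4.90 %.

The rest is read, not reckoned. South-west at 20.0 h has an equivalent time of 42.9 h; the line gives 25.0 %, more than its reading of 19 %. Zeta's equivalent time is 56.5 h, and its line value of 34.6 % stands above north's 31 % at 120 h. So the line is dropped there and south-west's reading of 19 % is taken as the estimate for zeta, the highest of the estimates.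

The forecast differs on the order, with 17 % in zeta, 26 % in gamma and 3 % in theta: “The middle flask should be highest, though this is uncertain.”

The simulation gives 20.5 % in zeta, 14.0 % in gamma and 3.39 % in theta, so zeta stands highest.

    substrate + partner → first product + by-product (k = 0.160 M⁻¹ h⁻¹, Ea = 74.0 kJ mol⁻¹)
    partner + first product → double product + by-product (k = 0.0900 M⁻¹ h⁻¹, Ea = 86.0 kJ mol⁻¹)
    partner + double product → tris adduct + by-product (k = 0.0360 M⁻¹ h⁻¹, Ea = 67.0 kJ mol⁻¹)
    partner + tris adduct → tetra adduct + by-product (k = 0.00700 M⁻¹ h⁻¹, Ea = 75.0 kJ mol⁻¹)
    substrate ⇌ dormant form (K = 1.90, k = 0.0280 h⁻¹, Ea = 113 kJ mol⁻¹, ΔH = 39.0 kJ mol⁻¹)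
    solid reagent ⇌ partner, rate k6*(cs6 - [partner]) while solid is left; crystals form when [partner] > cs6 (solubility = 0.450 M, k = 0.0590 h⁻¹)
    (constants at 35 °C)

Gamma's 14.0 % lies 0.80 percentage points below its line value of 14.8 %. The neighbouring flask is like gamma but kept at 30 °C. There the same ratio gives S = 0.595 and an equivalent time of 11.9 h, so the line gives 3.33 %. That flask holds 1.73 % double product, less than the line value, and at 20.0 h it still holds 58.2 % substrate and 20.4 % first product.

The data were generated by integration with made-up constants; scatter was added.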